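Complex with one exchanged was the product I wanted to count, at the end of a row of flasks that share one charge of starting complex and differ in their charge of incoming ligand.

common to all: starting complex 0.20 mM
- oak: incoming ligand 0.014 mM; run made earlier
- elm: incoming ligand 0.12 mM; run made earlier
- cedar: incoming ligand 0.45 mM; run made earlier
- teal: incoming ligand 0.0200 mM; time 6.0 min
- blue: incoming ligand 0.0600 mM; time 6.0 min
- grey: incoming ligand 0.200 mM; time 6.0 min
- amber: incoming ligand 0.600 mM; time 6.0 min

| oak: time / min | oak: complex with one exchanged / % | elm: time / min | elm: complex with one exchanged / % | cedar: time / min | cedar: complex with one exchanged / % |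
|---|---|---|---|---|---|
| 0.250 | 0.9 | 0.250 | 10.0 | 0.250 | 23.1 |
| 0.417 | 1.4 | 0.833 | 15.9 | 0.833 | 19.4 |
| 0.833 | 3.1 | 1.33 | 16.0 | 1.33 | 15.7 |
| 1.50 | 2.8 | 2.00 | 16.5 | 2.00 | 13.3 |
| 3.00 | 3.2 | 3.00 | 16.7 | 3.00 | 13.3 |

(readings scatter by 0.5 percentage points)

- candidate steps: starting complex + incoming ligand -> leaving ligand + complex with one exchanged; complex with one exchanged + incoming ligand -> leaving ligand + complex with two exchanged; complex with two exchanged + incoming ligand -> leaving ligand + complex with three exchanged; complex with one exchanged <-> isomer of the product
- "hardly changes" means that all values lie within two and a half points (for a concentration: within two and a half percent of the largest)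

- amount of complex with one exchanged at the end, in percent of the starting complex charged for teal, blue, grey, amber, in this order
- how that number moves from the first to the last of them (rises all the way / falls all the way / rises, then falls / hardly changes / falls, then rises)

I kept books on the incoming ligand, the limiting reagent of the smaller charges. Each ligand that reacts frees one leaving ligand and makes one entry: a complex with one exchanged, its isomer, or a further exchange on a complex already counted.

In the oak run the first entry did not hold the whole charge. The oak run was charged 7.00 % of ligand per starting complex, yet its readings from 0.833 min on averaged 3.03 %. So oak gave 0.433, which I called the yield per ligand: [complex with one exchanged] on the plateau, divided by [incoming ligand] charged per [starting complex] charged. It is a reading, with a scatter of 0.5 percentage points on each point.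

The elm run, with 60.0 % charged, gave 0.278, lower than oak. The cedar run, with 225 % charged, gave 0.0591. I read this fall as the correction: ligand entered on further exchanges.

Keeping oak's yield for teal and reading the yield on a straight line between the runs for blue and grey, I committed to 4.33 % for teal, 11.0 % for blue and 22.5 % for grey. Amber, at 300 %, lay past cedar, so I set it below cedar's 13.3 %.

The forecast stood at 4.1 %, 10.4 %, 20.6 % and 3.6 %, shape rises, then falls, lower than my figure for grey, on the ground that “The plateaus mean the ligand runs out”.

The flasks gave 4.86 %, 11.6 %, 19.0 % and 3.88 %, and the row rises, then falls.

    starting complex + incoming ligand → leaving ligand + complex with one exchanged (k = 88.1 M⁻¹ s⁻¹)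
    complex with one exchanged + incoming ligand → leaving ligand + complex with two exchanged (k = 149 M⁻¹ s⁻¹)
    complex with two exchanged + incoming ligand → leaving ligand + complex with three exchanged (k = 275 M⁻¹ s⁻¹)
    complex with one exchanged ⇌ isomer of the product (K = 0.830, k = 0.0200 s⁻¹)

At 6.00 min teal held 0.17 % of its ligand, so its books had closed. Its yield per ligand came to 0.486, above oak's reading. In blue the yield per ligand came to 0.387, and oak's 0.433 on that charge makes 13.0 %, against the 11.6 % found. At the end blue held 2.79 % of complex with two exchanged and 1.07 % of complex with three exchanged.

(The data are simulated for substances that don't exist; scatter was added.)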